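**Assumption:** the target is read as the (7E,12Z,18S,20Z)-isomer exactly as drawn, and 4-methoxy-3-methylfuran-2(5H)-one (14) is taken as a catalogue compound.

## Retrosynthetic overview

1. Target ⇐ O-demethylation of its 4-O-methyl ether ⇐ vinylogous aldol/E1cB condensation (C20=C21, Z) of 4-methoxy-3-methylfuran-2(5H)-one with a (2S)-2-methyl aldehyde.
2. (2S)-Aldehyde ⇐ amine/chiral-phosphate transfer hydrogenation of the (E)-2-methyl-2-enal with enantioselective enamine protonation (sets C18, the only stereocentre; new).
3. Enal ⇐ ω-selective SeO2 allylic oxidation of the furanyl triene chain.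
4. Chain ⇐ allyl–allyl C10–C11 coupling of nerylbarium chloride (nerol supplies 12Z) with an (E)-allylic bromide from perillene (3-bromofuran + homoprenyl Grignard, then SeO2 and Appel; supplies 7E).
5. Rings: neither ring is constructed; the furan enters first with 3-bromofuran (step 1) and the butenolide last as the methyl tetronate (step 8).

## Route

Step 1
Reactants: 1 3-bromofuran; 2 5-bromo-2-methylpent-2-ene
Product: 4 perillene [3-(4-methylpent-3-en-1-yl)furan], via homoprenylmagnesium bromide 3 (not isolated)
Conditions: 2, Mg, THF, rt; then 1, NiCl2(dppp) (2 mol %), Et2O, 0 °C to reflux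
Reagents that add atoms: none
Why: Kumada–Tamao–Corriu coupling of a primary alkyl Grignard reagent with the heteroaryl bromide under the divalent nickel diphosphine precatalyst, whose chelating ligand suppresses β-hydride elimination while the trisubstituted olefin is inert.

Step 2
Reactants: 4 perillene
Product: 5 (2E)-5-(furan-3-yl)-2-methylpent-2-en-1-ol
Conditions: SeO2 (0.3 equiv), t-BuOOH (3 equiv), salicylic acid (0.1 equiv), CH2Cl2, 0 °C to rt
Reagents that add atoms: selenium dioxide, O=[Se]=O (oxygen donor, catalytic); tert-butyl hydroperoxide, CC(C)(C)OO (terminal oxidant that returns the oxygen to selenium)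
Why: Riley allylic oxidation (ene reaction then [2,3]-sigmatropic shift) hydroxylates only the E-methyl of the isopropylidene group, which fixes the 7E olefin geometry; the 3-alkylfuran is tolerated.

Step 3
Reactants: 5 (2E)-5-(furan-3-yl)-2-methylpent-2-en-1-ol
Product: 6 3-[(3E)-5-bromo-4-methylpent-3-en-1-yl]furan
Conditions: CBr4, PPh3, CH2Cl2, 0 °C; short silica plug, used at once
Reagents that add atoms: carbon tetrabromide, BrC(Br)(Br)Br
Why: Appel reaction, SN2 displacement of the alkoxyphosphonium at the primary allylic carbon under neutral conditions that spare the furan and keep the E geometry.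

Step 4
Reactants: 7 nerol [(2Z)-3,7-dimethylocta-2,6-dien-1-ol]
Product: 8 neryl chloride [(2Z)-1-chloro-3,7-dimethylocta-2,6-diene]
Conditions: PPh3, CCl4, 65 °C
Reagents that add atoms: carbon tetrachloride, ClC(Cl)(Cl)Cl
Why: Appel-type chlorination converts the primary allylic alcohol into the chloride without allylic transposition or Z to E isomerisation.

Step 5
Reactants: 8 neryl chloride; 6 3-[(3E)-5-bromo-4-methylpent-3-en-1-yl]furan
Product: 10 3-[(3E,7Z)-4,8,12-trimethyltrideca-3,7,11-trien-1-yl]furan, via nerylbarium chloride 9 (not isolated)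
Conditions: BaI2, lithium biphenylide (2 equiv), THF, rt (gives finely divided zerovalent barium); 8 (2 equiv), −78 °C, 30 min; then 6, −78 °C, 1 h
Reagents that add atoms: none
Why: allylbarium α,α′ cross-coupling: the allylbarium reagent is configurationally stable at −78 °C and attacks through its α-carbon in an SN2 displacement of the primary allylic bromide, forming C10–C11 with both the 12Z and the 7E olefins retained.

Step 6
Reactants: 10 3-[(3E,7Z)-4,8,12-trimethyltrideca-3,7,11-trien-1-yl]furan
Product: 12 (2E,6Z,10E)-13-(furan-3-yl)-2,6,10-trimethyltrideca-2,6,10-trienal, via allylic alcohol 11 (not isolated)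
Conditions: SeO2 (0.3 equiv), t-BuOOH (2 equiv), salicylic acid (0.1 equiv), CH2Cl2, 0 °C, stopped near 60% conversion (10 recovered); filter; then MnO2 (10 equiv), CH2Cl2, rt
Reagents that add atoms: selenium dioxide, O=[Se]=O (oxygen donor, catalytic); tert-butyl hydroperoxide, CC(C)(C)OO (terminal oxidant that returns the oxygen to selenium)
Why: Riley oxidation of polyprenyl chains prefers the E-methyl of the terminal isopropylidene, the least hindered and most electron-rich olefin, and MnO2 then takes the primary allylic alcohol selectively to the enal.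

Step 7
Reactants: 12 (2E,6Z,10E)-13-(furan-3-yl)-2,6,10-trimethyltrideca-2,6,10-trienal
Product: 13 (2S,6Z,10E)-13-(furan-3-yl)-2,6,10-trimethyltrideca-6,10-dienal
Conditions: 9-amino-9-deoxy-epi-quinine (10 mol %), (R)-TRIP [(R)-3,3′-bis(2,4,6-triisopropylphenyl)-1,1′-binaphthyl-2,2′-diyl hydrogen phosphate] (20 mol %), di-tert-butyl Hantzsch ester (1.2 equiv), H2O (2 equiv), MTBE, 0 °C, 24 h; cold silica plug, used the same day (ee assayed on a NaBH4-reduced aliquot)
Reagents that add atoms: none
Why: Proposed new method: iminium–enamine transfer hydrogenation of an acyclic (E)-2-methylalk-2-enal in which the stereocentre is created at Cα. The primary amine condenses with the α-branched enal to an s-trans iminium ion paired with the chiral phosphate, the Hantzsch ester delivers hydride to C17 to give a geometrically defined E-enamine, and the quinuclidinium N–H/phosphoric acid of the chiral ion pair protonates the Re face of C18 faster than the enamine can equilibrate, giving the 2S aldehyde after hydrolysis (this amine/acid pair is the working choice; the pseudo-enantiomeric 9-amino-9-deoxy-epi-quinidine/(S)-TRIP pair gives the opposite sense). The closest known reaction types are the iminium-catalysed Hantzsch-ester reduction of β,β-disubstituted enals (stereocentre at Cβ), primary-amine/chiral-phosphate activation of α-branched enals, and primary-amine-catalysed conjugate addition with enantioselective enamine protonation of α-substituted acroleins.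

Step 8
Reactants: 13 (2S,6Z,10E)-13-(furan-3-yl)-2,6,10-trimethyltrideca-6,10-dienal; 14 4-methoxy-3-methylfuran-2(5H)-one
Product: 18 (5Z)-4-methoxy-3-methyl-5-[(2S,6Z,10E)-13-(furan-3-yl)-2,6,10-trimethyltrideca-6,10-dien-1-ylidene]furan-2(5H)-one, via lithium furanolate 15 (not isolated), via lithium aldolate 16 (not isolated), via aldol mesylate 17 (not isolated)
Conditions: 14, LiN(iPr)2, THF, −78 °C; 13, −78 °C, 30 min; MsCl (3 equiv), −78 to 0 °C; DBU (5 equiv), 0 °C to rt, 1–2 h
Reagents that add atoms: none
Why: vinylogous aldol addition of the aromatic lithium 2-furanolate through C5 is fast at −78 °C, so the α-stereocentre of 13 is not enolised; mesylation and E1cB elimination then give the 5-ylidene butenolide, with Z favoured because the E isomer suffers allylic strain against the 4-methoxy group.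

Step 9
Reactants: 18 (5Z)-4-methoxy-3-methyl-5-[(2S,6Z,10E)-13-(furan-3-yl)-2,6,10-trimethyltrideca-6,10-dien-1-ylidene]furan-2(5H)-one
Product: 20 (5Z)-5-[(2S,6Z,10E)-13-(furan-3-yl)-2,6,10-trimethyltrideca-6,10-dien-1-ylidene]-4-hydroxy-3-methylfuran-2(5H)-one (target), via sodium tetronate 19 (not isolated)
Conditions: NaSEt (3 equiv), DMF, rt; then cold 1 M HCl to pH 3, EtOAc
Reagents that add atoms: none
Why: SN2 O-demethylation of the vinylogous methyl carbonate by the soft thiolate (the tetronate is a carboxylate-like leaving group); no strong acid is used, so the furan and olefins survive, and the product anion shields C18 from epimerisation.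

## Compound list

1 | 3-bromofuran | Brc1ccoc1 | starting material
2 | 5-bromo-2-methylpent-2-ene | CC(C)=CCCBr | starting material
3 | (4-methylpent-3-en-1-yl)magnesium bromide (formed in situ) | CC(C)=CCC[Mg]Br | intermediate
4 | perillene, 3-(4-methylpent-3-en-1-yl)furan | CC(C)=CCCc1ccoc1 | intermediate
5 | (2E)-5-(furan-3-yl)-2-methylpent-2-en-1-ol | OC/C(C)=C/CCc1ccoc1 | intermediate
6 | 3-[(3E)-5-bromo-4-methylpent-3-en-1-yl]furan | BrC/C(C)=C/CCc1ccoc1 | intermediate
7 | nerol, (2Z)-3,7-dimethylocta-2,6-dien-1-ol | CC(C)=CCC/C(C)=C\CO | starting material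
8 | neryl chloride, (2Z)-1-chloro-3,7-dimethylocta-2,6-diene | CC(C)=CCC/C(C)=C\CCl | intermediate
9 | [(2Z)-3,7-dimethylocta-2,6-dien-1-yl]barium chloride (formed in situ) | CC(C)=CCC/C(C)=C\C[Ba]Cl | intermediate
10 | 3-[(3E,7Z)-4,8,12-trimethyltrideca-3,7,11-trien-1-yl]furan | CC(C)=CCC/C(C)=C\CC/C(C)=C/CCc1ccoc1 | intermediate
11 | (2E,6Z,10E)-13-(furan-3-yl)-2,6,10-trimethyltrideca-2,6,10-trien-1-ol (formed in situ) | OC/C(C)=C/CC/C(C)=C\CC/C(C)=C/CCc1ccoc1 | intermediate
12 | (2E,6Z,10E)-13-(furan-3-yl)-2,6,10-trimethyltrideca-2,6,10-trienal | O=C/C(C)=C/CC/C(C)=C\CC/C(C)=C/CCc1ccoc1 | intermediate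
13 | (2S,6Z,10E)-13-(furan-3-yl)-2,6,10-trimethyltrideca-6,10-dienal | O=C[C@@H](C)CCC/C(C)=C\CC/C(C)=C/CCc1ccoc1 | intermediate
14 | 4-methoxy-3-methylfuran-2(5H)-one | COC1=C(C)C(=O)OC1 | starting material
15 | lithium 4-methoxy-3-methylfuran-2-olate (formed in situ) | [Li+].[O-]c1occ(OC)c1C | intermediate
16 | lithium alkoxide of 5-[(2S,6Z,10E)-13-(furan-3-yl)-1-hydroxy-2,6,10-trimethyltrideca-6,10-dien-1-yl]-4-methoxy-3-methylfuran-2(5H)-one, diastereomer mixture at the two new centres (formed in situ) | [Li+].[O-]C(C1OC(=O)C(C)=C1OC)[C@@H](C)CCC/C(C)=C\CC/C(C)=C/CCc1ccoc1 | intermediate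
17 | methanesulfonate of the aldol 16 (formed in situ) | CS(=O)(=O)OC(C1OC(=O)C(C)=C1OC)[C@@H](C)CCC/C(C)=C\CC/C(C)=C/CCc1ccoc1 | intermediate
18 | (5Z)-4-methoxy-3-methyl-5-[(2S,6Z,10E)-13-(furan-3-yl)-2,6,10-trimethyltrideca-6,10-dien-1-ylidene]furan-2(5H)-one | CC1=C(OC)/C(=C/[C@@H](C)CCC/C(C)=C\CC/C(C)=C/CCc2ccoc2)OC1=O | intermediate
19 | sodium salt of 20 (formed in situ) | CC1=C([O-])/C(=C/[C@@H](C)CCC/C(C)=C\CC/C(C)=C/CCc2ccoc2)OC1=O.[Na+] | intermediate
20 | (5Z)-5-[(2S,6Z,10E)-13-(furan-3-yl)-2,6,10-trimethyltrideca-6,10-dien-1-ylidene]-4-hydroxy-3-methylfuran-2(5H)-one | CC1=C(O)/C(=C/[C@@H](C)CCC/C(C)=C\CC/C(C)=C/CCc2ccoc2)OC1=O | target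

## Step count and risks

Total step count: 9. Longest linear sequence: 8 (steps 1, 2, 3, 5, 6, 7, 8, 9).

Three steps most likely to fail:

**Step 7 (the proposed new reaction).** The enantioselectivity of the enamine protonation is untested. The enamine may lose its geometry by imine tautomerisation, the product aldehyde can racemise by re-forming the enamine, and the primary amine can be consumed by reductive amination. The fallback uses known chemistry, sets out from enal 12 and returns to the route at aldehyde 13. Enal 12 is reduced with an (S)-selective flavin-dependent ene-reductase of the Old Yellow Enzyme class (NADPH recycled with glucose/glucose dehydrogenase, phosphate buffer pH 7 with an MTBE layer), coupled with an NADPH-dependent alcohol dehydrogenase that removes the aldehyde as it forms. This class of enzyme is established for (E)-2-methylalk-2-enals and gives (2S,6Z,10E)-13-(furan-3-yl)-2,6,10-trimethyltrideca-6,10-dien-1-ol F1. Dess–Martin periodinane (NaHCO3, CH2Cl2, 0 °C) then returns 13 without touching the stereocentre.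

**Step 6.** The two internal trisubstituted olefins (oxidation at C10 or C15) can compete with the terminal one, and conversion must be held back. The fallback sets out from 8 and 6 and returns to the route at 12, moving the oxidation to a stage where only one olefin is reactive. Chloride 8 is converted (PhSO2Na, DMF) into neryl phenyl sulfone F2, in which the 2,3-olefin is deactivated by the allylic sulfonyl group. SeO2/t-BuOOH then oxidises only the isopropylidene E-methyl to (2E,6Z)-2,6-dimethyl-8-(phenylsulfonyl)octa-2,6-dien-1-ol F4. Its dianion (n-BuLi, 2.1 equiv, THF, −78 °C) is C-alkylated by bromide 6 to (2E,6Z,10E)-13-(furan-3-yl)-2,6,10-trimethyl-8-(phenylsulfonyl)trideca-2,6,10-trien-1-ol F5. Reductive desulfonylation (PdCl2(dppp) cat., LiBHEt3, THF, 0 °C; hydride goes to the less hindered allyl terminus) gives alcohol 11, here isolated, and MnO2 oxidises it to 12.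

**Step 5.** Preparing reactive barium is demanding, and Wurtz homocoupling of 8 or SN2′ attack on 6 would lower the yield. The fallback sets out from 8 and 6 and returns to the route at 10 by a sulfone-stabilised coupling. Chloride 8 and PhSO2Na (DMF, rt) give [(2Z)-3,7-dimethylocta-2,6-dien-1-yl]sulfonylbenzene F2. Its lithio derivative (n-BuLi, THF, −78 °C) is alkylated by 6 to 3-[(3E,7Z)-4,8,12-trimethyl-6-(phenylsulfonyl)trideca-3,7,11-trien-1-yl]furan F3. PdCl2(dppp) (cat.)/LiBHEt3 (THF, 0 °C) then removes the sulfonyl group, with the olefin position and geometry expected to be retained (hydride enters at the secondary terminus), to give 10.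

## Further compounds

F1 | step 7 | (2S,6Z,10E)-13-(furan-3-yl)-2,6,10-trimethyltrideca-6,10-dien-1-ol | OC[C@@H](C)CCC/C(C)=C\CC/C(C)=C/CCc1ccoc1
F2 | step 5 | [(2Z)-3,7-dimethylocta-2,6-dien-1-yl]sulfonylbenzene (neryl phenyl sulfone) | CC(C)=CCC/C(C)=C\CS(=O)(=O)c1ccccc1
F3 | step 5 | 3-[(3E,7Z)-4,8,12-trimethyl-6-(phenylsulfonyl)trideca-3,7,11-trien-1-yl]furan | CC(C)=CCC/C(C)=C\C(S(=O)(=O)c1ccccc1)C/C(C)=C/CCc1ccoc1
F4 | step 6 | (2E,6Z)-2,6-dimethyl-8-(phenylsulfonyl)octa-2,6-dien-1-ol | OC/C(C)=C/CC/C(C)=C\CS(=O)(=O)c1ccccc1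
F5 | step 6 | (2E,6Z,10E)-13-(furan-3-yl)-2,6,10-trimethyl-8-(phenylsulfonyl)trideca-2,6,10-trien-1-ol | OC/C(C)=C/CC/C(C)=C\C(S(=O)(=O)c1ccccc1)C/C(C)=C/CCc1ccoc1
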